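**Remark:** the target SMILES defines a (2R)-2-methylbutanoate and a (2E)-3-methylpent-2-enoate; both acids are assumed to be purchasable in this form.

**Strategy.** The cyclopentanone ring (C-1, C-2, C-3, C-3a, C-7a; indane numbering) carries the C-2 ketone and, on C-3, the oxygenated two-carbon side chain: a 1,3-dioxygenation that maps onto the acyl shift of an α,β-epoxy ketone. The route therefore builds, from (R)-cryptone, a trans-fused cadinane-type decalin whose 2-methylcyclohexenone ring is epoxidised; BF3 then moves the ring acyl carbon from the methyl-bearing oxirane carbon to its neighbour, contracting the six-membered ring to the cyclopentanone and expelling the former ring carbon as the acetyl group, as in the presumed cadinane-to-oplopane biogenesis. A ruthenium-catalysed transfer hydrogenation finally turns the acetyl group into the (S)-carbinol.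

Key step: step 13

Locants: compounds 12–19 use the naphthalen-2(1H)-one numbering of 12 (C-2 carbonyl, C-3 methyl-bearing carbon, C-4a and C-8a ring fusion, C-8 methylidene carbon); 20 and 21 use indane numbering.

**Step 1**
Reactants: 1 3-methylbutanal; 2 but-3-en-2-one
Product: 3 (2R)-5-oxo-2-(propan-2-yl)hexanal
Conditions: (R)-2-(methoxydiphenylmethyl)pyrrolidine (5 mol%), ethyl 3,4-dihydroxybenzoate (20 mol%), neat, 4 °C
Reagents that add atoms: none
Why: Enamine-catalysed asymmetric Michael addition, in which the diarylmethyl group of the (R)-catalyst shields one face of the (E)-enamine so that the enone should add to the face that gives the (R)-aldehyde.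

**Step 2**
Reactants: 3 (2R)-5-oxo-2-(propan-2-yl)hexanal
Product: 4 (4R)-4-(propan-2-yl)cyclohex-2-en-1-one ((R)-cryptone)
Conditions: LiOH (0.1 equiv), iPrOH, 25 °C
Reagents that add atoms: none
Why: Intramolecular aldol condensation of the methyl ketone onto the aldehyde followed by E1cB dehydration, under base mild enough to leave the stereocentre untouched.

**Step 3**
Reactants: 4 (R)-cryptone; 5 vinylmagnesium bromide; 6 1-bromobut-2-yne
Product: 8 (2S,3R,4R)-2-(but-2-yn-1-yl)-3-ethenyl-4-(propan-2-yl)cyclohexan-1-one, via bromomagnesium enolate 7 (not isolated)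
Conditions: CH2=CHMgBr, CuBr·SMe2 (10 mol%), THF, −78 → −40 °C; then HMPA, 6, −40 → 0 °C
Reagents that add atoms: none
Why: Copper-catalysed conjugate addition anti to the C-4 isopropyl group gives a regiodefined enolate that is C-alkylated (SN2) trans to the new vinyl group, so all three ring substituents end equatorial, which is also the thermodynamically favoured array.

**Step 4**
Reactants: 8 (2S,3R,4R)-2-(but-2-yn-1-yl)-3-ethenyl-4-(propan-2-yl)cyclohexan-1-one
Product: 9 (2S,3R,4R)-3-ethenyl-2-(2-oxobutyl)-4-(propan-2-yl)cyclohexan-1-one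
Conditions: NaAuCl4 (2 mol%), MeOH/H2O (10:1), 65 °C
Reagents that add atoms: water, O
Why: Gold-catalysed alkyne hydration in which the ring carbonyl oxygen attacks the activated alkyne in the 5-exo-dig mode, so the new carbonyl lands on the alkyne carbon nearer the ring (1,4-diketone) while the vinyl group stays inert.

**Step 5**
Reactants: 9 (2S,3R,4R)-3-ethenyl-2-(2-oxobutyl)-4-(propan-2-yl)cyclohexan-1-one
Product: 10 (1R,2S,6R)-3-oxo-2-(2-oxobutyl)-6-(propan-2-yl)cyclohexane-1-carbaldehyde
Conditions: O3, CH2Cl2/MeOH (4:1), −78 °C; then Me2S, −78 → 25 °C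
Reagents that add atoms: ozone, [O-][O+]=O
Why: Ozonolysis of the only alkene with reductive work-up; the new formyl-bearing carbon is equatorial, so enolisation cannot erode it.

**Step 6**
Reactants: 10 (1R,2S,6R)-3-oxo-2-(2-oxobutyl)-6-(propan-2-yl)cyclohexane-1-carbaldehyde
Product: 11 (4R,4aS,8aS)-6-methyl-4-(propan-2-yl)-3,4,4a,8a-tetrahydronaphthalene-1,7(2H,8H)-dione (trans-fused)
Conditions: KOH (0.2 equiv), MeOH, 0 → 25 °C
Reagents that add atoms: none
Why: Intramolecular aldol condensation in which the methylene carbon of the ethyl ketone attacks the far more electrophilic aldehyde (6-(enolendo)-exo-trig) and E1cB dehydration gives the 2-methyl enone, the epimerisable ring-fusion carbons settling in the trans-decalin.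

**Step 7**
Reactants: 11 (4R,4aS,8aS)-6-methyl-4-(propan-2-yl)-3,4,4a,8a-tetrahydronaphthalene-1,7(2H,8H)-dione
Product: 12 (4aS,5R,8aS)-3-methyl-8-methylidene-5-(propan-2-yl)-4a,5,6,7,8,8a-hexahydronaphthalen-2(1H)-one
Conditions: Ph3PCH3Br (1.2 equiv), KOtBu (1.15 equiv), THF, 0 °C
Reagents that add atoms: methyltriphenylphosphonium bromide (used as its ylide), C[P+](c1ccccc1)(c1ccccc1)c1ccccc1.[Br-]
Why: Wittig methylenation, chemoselective because the non-stabilised ylide adds to the saturated ketone much faster than to the conjugated, α-substituted enone carbonyl.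

**Step 8**
Reactants: 12 (4aS,5R,8aS)-3-methyl-8-methylidene-5-(propan-2-yl)-4a,5,6,7,8,8a-hexahydronaphthalen-2(1H)-one
Product: 13 3,4-epoxide of 12 (oxirane oxygen cis to H-8a, anti to H-4a)
Conditions: 30% H2O2, NaOH (0.2 equiv), MeOH, 0 °C
Reagents that add atoms: hydrogen peroxide, OO
Why: Weitz–Scheffer nucleophilic epoxidation, selective for the electron-poor enone alkene, with hydroperoxide expected to attack C-4 axially, anti to the axial H-4a (the face is not critical because C-4 is reset in step 13).

**Step 9**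
Reactants: 13 3,4-epoxide of 12
Product: 14 1-hydroxy derivative of 13 (1-OH axial, cis to H-4a)
Conditions: NaN(SiMe3)2, THF, −78 °C; 2-(phenylsulfonyl)-3-phenyloxaziridine, −78 °C; then AcOH
Reagents that add atoms: 2-(phenylsulfonyl)-3-phenyloxaziridine, O=S(=O)(c1ccccc1)N1OC1c1ccccc1
Why: Enolate hydroxylation with an N-sulfonyloxaziridine at C-1, the only carbon with α-hydrogens, where oxygen should enter axially on the face opposite the oxirane oxygen, an orientation that also avoids peri strain with the C-8 methylidene group.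

**Step 10**
Reactants: 14 1-hydroxy derivative of 13; 15 (2R)-2-methylbutanoic acid
Product: 16 (2R)-2-methylbutanoate of 14 at O-1
Conditions: DCC, DMAP (0.1 equiv), CH2Cl2, 0 → 25 °C
Reagents that add atoms: none
Why: Steglich esterification, which acylates the α-hydroxy ketone with retention at both stereocentres.

**Step 11**
Reactants: 16 (2R)-2-methylbutanoate of 14
Product: 17 7-hydroxy derivative of 16 (7-OH axial, cis to H-8a)
Conditions: SeO2 (0.5 equiv), tBuOOH (3 equiv), CH2Cl2, 25 °C
Reagents that add atoms: selenium dioxide, O=[Se]=O; tert-butyl hydroperoxide, CC(C)(C)OO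
Why: Selenium dioxide allylic hydroxylation (ene reaction, then [2,3]-sigmatropic shift) of the 1,1-disubstituted alkene at the ring CH2 in preference to the ring-fusion CH, with the axial hydrogen removed and oxygen returned on the same axial face, as is usual for exocyclic methylene groups on trans-fused rings.

**Step 12**
Reactants: 17 7-hydroxy derivative of 16; 18 (2E)-3-methylpent-2-enoic acid
Product: 19 7-O-[(2E)-3-methylpent-2-enoyl] derivative of 17
Conditions: DCC, DMAP (0.2 equiv), CH2Cl2, 25 °C
Reagents that add atoms: none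
Why: Steglich esterification; carbodiimide activation avoids the acid chloride and its vinylketene, so the (E)-geometry and the conjugation of the acid should be kept.

**Step 13**
Reactants: 19 7-O-[(2E)-3-methylpent-2-enoyl] derivative of 17
Product: 20 (1R,3R,3aR,4R,6S,7aS)-3-acetyl-7-methylidene-1-{[(2R)-2-methylbutanoyl]oxy}-2-oxo-4-(propan-2-yl)octahydro-1H-inden-6-yl (2E)-3-methylpent-2-enoate
Conditions: BF3·OEt2 (0.5 equiv), CH2Cl2, −40 → 0 °C
Reagents that add atoms: none
Why: BF3 coordinates the oxirane oxygen and the C-4–O bond (β to the carbonyl, the only position where positive charge is tolerated) breaks while the ring acyl carbon C-2 shifts from C-3 to C-4 with inversion at C-4, so that C-3 leaves the ring and becomes the acetyl carbonyl (semipinacol-type 1,2-acyl shift). The closest known reaction type is the Lewis-acid rearrangement of 2,3-epoxycyclohexanones to ring-contracted 2-acylcyclopentanones, and the change mirrors the presumed cadinane-to-oplopane ring contraction. The five-membered ring is closed by this three-centre suprafacial 1,2-shift within the existing six-membered ring, not by a new cyclisation, so the trans ring fusion and the C-1 acyloxy centre are carried over unchanged. The only new stereocentre, the acyl-bearing ring carbon (C-3 of 20), is formed by inversion and, lying between two carbonyl groups, should equilibrate through the enol to the side-chain orientation cis to H-3a, away from the peri isopropyl-bearing carbon. The step needs opening at C-4 and not C-3, and migration of the acyl and not the methyl group: the carbonyl deactivates C-3 towards ionisation, acyl groups migrate far better than methyl, and the C-3 methyl group excludes the competing hydride shift to a 1,2-dione. Sub-stoichiometric BF3·OEt2 at low temperature is chosen to spare the allylic enoate and the methylidene group.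

**Step 14**
Reactants: 20 3-acetyl oplopane diester
Product: 21 (1R,3R,3aR,4R,6S,7aS)-3-[(1S)-1-hydroxyethyl]-7-methylidene-1-{[(2R)-2-methylbutanoyl]oxy}-2-oxo-4-(propan-2-yl)octahydro-1H-inden-6-yl (2E)-3-methylpent-2-enoate (CNP0224363.1)
Conditions: RuCl(TsDPEN)(p-cymene) (2 mol%, whichever enantiomer leads to the (S)-carbinol), HCO2H/Et3N (5:2), CH2Cl2, 25 °C
Reagents that add atoms: none
Why: Asymmetric transfer hydrogenation with dynamic kinetic resolution (monoreduction of a 2-substituted 1,3-diketone), in which the unhindered methyl ketone should be reduced in preference to the ring carbonyl flanked by two methine carbons, the catalyst sets the (S)-carbinol, and C-3 stays in its favoured configuration through enol equilibration.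

**Compound list**
1 | 3-methylbutanal | CC(C)CC=O | starting material
2 | but-3-en-2-one | CC(=O)C=C | starting material
3 | (2R)-5-oxo-2-(propan-2-yl)hexanal | O=C[C@@H](C(C)C)CCC(C)=O | intermediate
4 | (4R)-4-(propan-2-yl)cyclohex-2-en-1-one ((R)-cryptone) | O=C1C=C[C@@H](C(C)C)CC1 | intermediate
5 | vinylmagnesium bromide | C=C[Mg]Br | starting material
6 | 1-bromobut-2-yne | CC#CCBr | starting material
7 | bromomagnesium (3R,4R)-3-ethenyl-4-(propan-2-yl)cyclohex-1-en-1-olate | Br[Mg]OC1=C[C@H](C=C)[C@@H](C(C)C)CC1 | intermediate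
8 | (2S,3R,4R)-2-(but-2-yn-1-yl)-3-ethenyl-4-(propan-2-yl)cyclohexan-1-one | O=C1[C@@H](CC#CC)[C@H](C=C)[C@@H](C(C)C)CC1 | intermediate
9 | (2S,3R,4R)-3-ethenyl-2-(2-oxobutyl)-4-(propan-2-yl)cyclohexan-1-one | O=C1[C@@H](CC(=O)CC)[C@H](C=C)[C@@H](C(C)C)CC1 | intermediate
10 | (1R,2S,6R)-3-oxo-2-(2-oxobutyl)-6-(propan-2-yl)cyclohexane-1-carbaldehyde | O=C1[C@@H](CC(=O)CC)[C@H](C=O)[C@@H](C(C)C)CC1 | intermediate
11 | (4R,4aS,8aS)-6-methyl-4-(propan-2-yl)-3,4,4a,8a-tetrahydronaphthalene-1,7(2H,8H)-dione | O=C1[C@@H]2[C@H](C=C(C)C(=O)C2)[C@@H](C(C)C)CC1 | intermediate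
12 | (4aS,5R,8aS)-3-methyl-8-methylidene-5-(propan-2-yl)-4a,5,6,7,8,8a-hexahydronaphthalen-2(1H)-one | C=C1[C@@H]2[C@H](C=C(C)C(=O)C2)[C@@H](C(C)C)CC1 | intermediate
13 | 3,4-epoxide of 12, oxirane oxygen cis to H-8a | C=C1[C@@H]2[C@H]([C@H]3O[C@@]3(C)C(=O)C2)[C@@H](C(C)C)CC1 | intermediate
14 | 1-hydroxy derivative of 13, 1-OH axial and cis to H-4a | C=C1[C@@H]2[C@H]([C@H]3O[C@@]3(C)C(=O)[C@@H]2O)[C@@H](C(C)C)CC1 | intermediate
15 | (2R)-2-methylbutanoic acid | CC[C@@H](C)C(=O)O | starting material
16 | (2R)-2-methylbutanoate of 14 at O-1 | C=C1[C@@H]2[C@H]([C@H]3O[C@@]3(C)C(=O)[C@@H]2OC(=O)[C@H](C)CC)[C@@H](C(C)C)CC1 | intermediate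
17 | 7-hydroxy derivative of 16, 7-OH axial and cis to H-8a | C=C1[C@@H]2[C@H]([C@H]3O[C@@]3(C)C(=O)[C@@H]2OC(=O)[C@H](C)CC)[C@@H](C(C)C)C[C@@H]1O | intermediate
18 | (2E)-3-methylpent-2-enoic acid | CC/C(C)=C/C(=O)O | starting material
19 | 7-O-[(2E)-3-methylpent-2-enoyl] derivative of 17 | C=C1[C@@H]2[C@H]([C@H]3O[C@@]3(C)C(=O)[C@@H]2OC(=O)[C@H](C)CC)[C@@H](C(C)C)C[C@@H]1OC(=O)/C=C(\C)CC | intermediate
20 | (1R,3R,3aR,4R,6S,7aS)-3-acetyl-7-methylidene-1-{[(2R)-2-methylbutanoyl]oxy}-2-oxo-4-(propan-2-yl)octahydro-1H-inden-6-yl (2E)-3-methylpent-2-enoate | C=C1[C@@H]2[C@H]([C@H](C(C)=O)C(=O)[C@@H]2OC(=O)[C@H](C)CC)[C@@H](C(C)C)C[C@@H]1OC(=O)/C=C(\C)CC | intermediate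
21 | (1R,3R,3aR,4R,6S,7aS)-3-[(1S)-1-hydroxyethyl]-7-methylidene-1-{[(2R)-2-methylbutanoyl]oxy}-2-oxo-4-(propan-2-yl)octahydro-1H-inden-6-yl (2E)-3-methylpent-2-enoate (CNP0224363.1) | C=C1[C@@H]2[C@H]([C@H]([C@H](C)O)C(=O)[C@@H]2OC(=O)[C@H](C)CC)[C@@H](C(C)C)C[C@@H]1OC(=O)/C=C(\C)CC | target

**Step count and risks**
Total step count: 14. Longest linear sequence: 14 steps (from 1 and 2 to 21).

Steps most likely to fail:

Step 14. What may go wrong: hydride transfer to the ring carbonyl, which is activated by the neighbouring acyloxy group, may compete with reduction of the acetyl group, or both carbonyls may be reduced. The fallback sets out from 20 and comes back at 21. Compound 20 is reduced at both carbonyl groups with the same ruthenium catalyst at longer reaction time to the diol F1. The less hindered side-chain hydroxyl is silylated selectively (Et3SiCl, imidazole, CH2Cl2, −20 °C) to the mono(triethylsilyl) ether F2. The ring carbinol is oxidised back with Dess–Martin periodinane to the silyl-protected ketone F3, and HF·pyridine in THF then frees 21.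

Step 13. What may go wrong: Lewis-acid ionisation of the allylic enoate, or proton loss from the developing cation, may outrun the acyl shift. The fallback sets out from 16 and comes back at 21. The BF3 rearrangement is run on 16, which carries no allylic ester, to give the β-diketone F4. Transfer hydrogenation as in step 14 gives the hydroxy ketone F5, and Et3SiOTf with 2,6-lutidine gives its triethylsilyl ether F6. SeO2/tBuOOH gives the allylic alcohol F7, esterification with 18 (DCC, DMAP) gives the silyl-protected ketone F3, and HF·pyridine gives 21.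

Step 11. What may go wrong: oxygen may be delivered on the equatorial face of the allyl system (poor facial selectivity). The fallback sets out from 16 and comes back at 19. If the oxidation gives mainly the equatorial C-7 alcohol F8, this is esterified with 18 under Mitsunobu conditions (PPh3, DIAD, toluene, 0 °C), which inverts C-7 and gives 19 directly.

**Further compounds**
F1 | step 14 | 2,1'-diol from reduction of both carbonyl groups of 20 (ring OH cis to the C-1 and C-3 substituents) | C=C1[C@@H]2[C@H]([C@H]([C@H](C)O)[C@H](O)[C@@H]2OC(=O)[C@H](C)CC)[C@@H](C(C)C)C[C@@H]1OC(=O)/C=C(\C)CC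
F2 | step 14 | side-chain triethylsilyl ether of F1 | C=C1[C@@H]2[C@H]([C@H]([C@H](C)O[Si](CC)(CC)CC)[C@H](O)[C@@H]2OC(=O)[C@H](C)CC)[C@@H](C(C)C)C[C@@H]1OC(=O)/C=C(\C)CC
F3 | step 14 | triethylsilyl ether of 21 | C=C1[C@@H]2[C@H]([C@H]([C@H](C)O[Si](CC)(CC)CC)C(=O)[C@@H]2OC(=O)[C@H](C)CC)[C@@H](C(C)C)C[C@@H]1OC(=O)/C=C(\C)CC
F4 | step 13 | 6-deoxy analogue of 20 (β-diketone from 16) | C=C1[C@@H]2[C@H]([C@H](C(C)=O)C(=O)[C@@H]2OC(=O)[C@H](C)CC)[C@@H](C(C)C)CC1
F5 | step 13 | (1S)-1-hydroxyethyl ketone from F4 | C=C1[C@@H]2[C@H]([C@H]([C@H](C)O)C(=O)[C@@H]2OC(=O)[C@H](C)CC)[C@@H](C(C)C)CC1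
F6 | step 13 | triethylsilyl ether of F5 | C=C1[C@@H]2[C@H]([C@H]([C@H](C)O[Si](CC)(CC)CC)C(=O)[C@@H]2OC(=O)[C@H](C)CC)[C@@H](C(C)C)CC1
F7 | step 13 | 6-hydroxy derivative of F6 (axial allylic alcohol) | C=C1[C@@H]2[C@H]([C@H]([C@H](C)O[Si](CC)(CC)CC)C(=O)[C@@H]2OC(=O)[C@H](C)CC)[C@@H](C(C)C)C[C@@H]1O
F8 | step 11 | C-7 epimer of 17 (equatorial allylic alcohol) | C=C1[C@@H]2[C@H]([C@H]3O[C@@]3(C)C(=O)[C@@H]2OC(=O)[C@H](C)CC)[C@@H](C(C)C)C[C@H]1O
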